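What stayed on my mind was a leftover: at the last reading of the winter run, 0.0806 M of X stood against 0.120 M of J charged. I named the charged J not showing as X the leftover 0.03940 M, the gap in the mass balance.

in all of them: J 0.120 M
- winter: 
- midnight: X 0.0600 M
- summer: time 11 h

| winter run: time / h | winter run: [X] / M | midnight run: time / h | midnight run: [X] / M |
|---|---|---|---|
| 0.73 | 0.0297 | 0.73 | 0.1115 |
| 1.5 | 0.0532 | 1.5 | 0.1376 |
| 2.2 | 0.0670 | 2.2 | 0.1494 |
| 2.9 | 0.0742 | 2.9 | 0.1520 |
| 3.7 | 0.0776 | 3.7 | 0.1538 |
| 4.4 | 0.0806 | 4.4 | 0.1547 |

(standard deviation of a reading: 0.001 M)

- X in the summer run at 11 h, as a share of the J charged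

- Overall: J -> X.
- Constant volume, constant temperature.

The summer run repeats the winter charge and goes on longer, so I reckoned only the correction to that last winter reading. My bench rule was that when each step gains about half of the step before, what is still to come equals the last gain. In the winter run one step added 0.007200 M, less than the 0.01380 M of the step before, which fits the rule. The asked time lies about 9.43 steps past the last reading, so I summed the series to its end. That gave a tail of 0.003000 M, and so 69.7% of the charge as X.

But the rule has a border. A difference of two readings scatters by 0.001414 M, and the last winter gain stands just 2.12 times above that. The last midnight gain, at 0.636 times, lies inside it, so that step of the midnight run could not test the halving. Earlier in the midnight run, the ratio of successive gains read 0.452 and then 0.220, so the halving held once and then failed.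

The forecast put the share higher than mine, at 70% within 67.5% to 73.5%, and read the stall as “a dying catalyst rather than equilibrium”. The flask gave 68.3%.

    J → X (0.1390 h⁻¹)
    J + X → 2 X (5.544 L mol⁻¹ h⁻¹)
    J → X (0.2030 h⁻¹)
    J → Vy (0.2491 h⁻¹)

The summer run thus kept 0.03800 M of its charge out of X at the asked time, which is nearly all of the winter leftover of 0.0394 M. The turning of J into Vy kept that charge from X. The same run without this turning reaches >99.9% instead of 68.3%, so it accounts for 100% of what is missing.

The numbers in the tables were computed on assumed constants; scatter was added.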